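Molar is my unit: each mole of substrate that reacts gets booked to the nucleophile that captures it, and the question is how those accounts close.

| flask | substrate | first nucleophile | second nucleophile | remark | time |
|---|---|---|---|---|---|
| north | 0.0082 M | 0.10 M | 0.055 M | run made earlier |  |
| north-west | 0.64 M | 0.10 M | 0.055 M | run made earlier |  |
| larch | 0.0060 M | 0.100 M | 0.0550 M |  | 2.0 min |
| ash | 0.015 M | 0.100 M | 0.0550 M |  | 2.0 min |
| birch | 0.050 M | 0.100 M | 0.0550 M |  | 2.0 min |
| elm | 0.15 M | 0.100 M | 0.0550 M |  | 2.0 min |
| oak | 0.50 M | 0.100 M | 0.0550 M |  | 2.0 min |

| run | time / s | target / % | substrate / % |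
|---|---|---|---|
| north | 10.0 | 10.0 | 25.5 |
| north | 12.0 | 8.4 | 20.5 |
| north | 15.0 | 9.9 | 12.0 |
| north | 25.0 | 10.9 | 2.9 |
| north | 40.0 | 10.7 | 0.3 |
| north | 60.0 | 10.4 | 0 |
| north-west | 10.0 | 11.6 | 72.2 |
| north-west | 12.0 | 12.6 | 70.6 |
| north-west | 15.0 | 11.5 | 70.2 |
| north-west | 25.0 | 9.3 | 69.1 |
| north-west | 40.0 | 7.1 | 66.1 |
| north-west | 60.0 | 4.9 | 65.6 |

(scatter of a reading: 1 percentage point)

* amount of target at the end, in percent of the substrate charged for larch, ash, birch, elm, oak, in this order
* how the row runs (falls all the way / rises, then falls / falls, then rises / rises all the way / hardly changes)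

- the numbers in the tables scatter by 1 percentage point (one standard deviation)
- "hardly changes" means that all values lie within two and a half points (for a concentration: within two and a half percent of the largest)

**Opening entry.** Suppose the two nucleophiles compete for the substrate. I call s the selectivity factor: how fast one molecule of first nucleophile captures, against one of second. North's charge is smaller than the second nucleophile's, so the charges roughly hold. Target stands at 10.4% there, which reads as s = 0.0638. At the start of any row flask, the first nucleophile's share is then 10.4%.

**The drift.** Since s lies below one, the second nucleophile drains faster, and the first's share climbs as it goes. The rule: the fraction of first nucleophile left equals the fraction of second left, raised to the power s.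

**Closing entries.** Booking the start share to the second nucleophile and applying the rule, I get 10.9% for larch and 11.8% for ash. Birch drifts further. A first pass gives 20.4%, and a second, using that share, gives 15.8%, so I commit to 18.1%. Elm's charge exceeds the second nucleophile's; that account closes, and the surplus gives a ceiling of 63.3%. Oak's ceiling is the first nucleophile's charge, 20.0%. In north-west, target falls from 12.6% at 12.0 s to 4.9% at 60.0 s, so I book oak under its ceiling. My row rises, then falls.

**The forecast.** It says 8%, 18%, 42%, 56%, 3.5%, and rises, then falls, holding that “its formation looks second-order in substrate”. We differ at ash and birch.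

**The flask.** It gives 10.6%, 11.4%, 16.7%, 54.8%, 4.12%, and rises, then falls.

    second nucleophile + intermediate → other capture product (k = 2230 M⁻¹ s⁻¹)
    first nucleophile + intermediate → target (k = 139 M⁻¹ s⁻¹)
    substrate + target → side product (k = 0.0465 M⁻¹ s⁻¹)
    substrate ⇌ intermediate (K = 0.0100, k = 0.153 s⁻¹)

**Where we part.** Birch parts us: 42% forecast, 16.7% found, with the second nucleophile still at 24% of its charge. Capture by the second nucleophile is the main reason for larch's low target: taken away there, target goes from 10.6% to 99.6%. Raising birch's 24% to the power 0.0638 leaves first nucleophile at 91.3%, against 92% simulated, and books 17.2% of target. The same step on ash, from 76%, books 11.7%, against 11.4% found.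

All runs stem from a simulated flask for substances that don't exist, noise included.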